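**Retrosynthetic overview**

1. The bicyclo[3.3.1]nonane is opened at the C1–C8 bond (between two quaternary carbons) to a tertiary enol ether, a dihydropyran fused to the trione ring; this ether is a stored C8 cation.
2. The key bond is that tertiary C8–O bond, made by a chemoselective Markovnikov addition of an enol O–H across the one 1,1-disubstituted alkene of a lavandulyl dienone; the same ring closure separates the two epimers at the quaternary carbon.
3. The lavandulyl dienone comes from alkylative dearomatization of a 3,5-digeranyl acylphloroglucinol with (S)-lavandulyl triflate (C5–C6 bond).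
4. The acylphloroglucinol comes from a Hoesch acylation of phloroglucinol with silyl-protected 3,4-dihydroxybenzonitrile and double C-geranylation; (S)-lavandulol comes from an Evans deconjugative prenylation, which sets C7.
5. Ring order: aromatic ring (bought) → dearomatized carbocycle A → temporary oxygen ring → carbocycle B of the bicycle (oxygen ring opened again).

Assumption: enol/keto tautomers are drawn in one form; in the fragment coupling the quaternary carbon forms as both epimers, and the numbered compound is the epimer that leads to the target.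

Abbreviations in names: geranyl = (2E)-3,7-dimethylocta-2,6-dien-1-yl; prenyl = 3-methylbut-2-en-1-yl.

**Route**

Step 1
Reactants: 1 3,4-dihydroxybenzonitrile
Product: 2 3,4-bis(triisopropylsilyloxy)benzonitrile
Conditions: i-Pr3SiCl, imidazole, DMF, 23 °C
Reagents that add atoms: chlorotriisopropylsilane, CC(C)[Si](Cl)(C(C)C)C(C)C
Why: Standard silylation of phenols; the bulky aryl silyl ethers tolerate the later acid, base and fluoride-free steps and come off at the end with fluoride without touching the alkenes.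

Step 2
Reactants: 2 3,4-bis(triisopropylsilyloxy)benzonitrile; 3 phloroglucinol
Product: 5 (2,4,6-trihydroxyphenyl)[3,4-bis(triisopropylsilyloxy)phenyl]methanone, via ketiminium chloride 4 (not isolated)
Conditions: ZnCl2, HCl (gas), Et2O, 0 °C; then H2O, 80 °C
Reagents that add atoms: water, O
Why: Hoesch acylation, for which phloroglucinol is the ideal arene; its symmetry allows only one C-acylation product and the ketiminium salt is hydrolysed to the ketone.

Step 3
Reactants: 5 (2,4,6-trihydroxyphenyl)[3,4-bis(triisopropylsilyloxy)phenyl]methanone; 6 geranyl bromide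
Product: 7 [3,5-digeranyl-2,4,6-trihydroxyphenyl][3,4-bis(triisopropylsilyloxy)phenyl]methanone
Conditions: 6 (2.1 equiv), DBU, THF, 0 to 23 °C
Reagents that add atoms: none
Why: C-allylation of the acylphloroglucinol phenoxide at its two free ring carbons by SN2 displacement, which keeps the E alkene of the geranyl group.

Step 4
Reactants: 8 (S)-4-benzyloxazolidin-2-one; 9 3-methylbut-2-enoyl chloride
Product: 11 (S)-4-benzyl-3-(3-methylbut-2-enoyl)oxazolidin-2-one, via lithium oxazolidinide 10 (not isolated)
Conditions: n-BuLi, THF, −78 °C; then 9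
Reagents that add atoms: none
Why: N-acylation of the lithiated Evans auxiliary by the acid chloride.

Step 5
Reactants: 11 (S)-4-benzyl-3-(3-methylbut-2-enoyl)oxazolidin-2-one; 12 prenyl bromide
Product: 14 (S)-4-benzyl-3-[(2S)-5-methyl-2-(prop-1-en-2-yl)hex-4-enoyl]oxazolidin-2-one, via sodium dienolate 13 (not isolated)
Conditions: NaN(SiMe3)2, THF, −78 °C; then 12
Reagents that add atoms: none
Why: Evans alkylation in its deconjugative form: γ-deprotonation gives the chelated (Z)-dienolate, which is prenylated at the α-carbon on the face opposite the benzyl group, setting the (2S) centre (the future C7).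

Step 6
Reactants: 14 (S)-4-benzyl-3-[(2S)-5-methyl-2-(prop-1-en-2-yl)hex-4-enoyl]oxazolidin-2-one
Product: 15 (S)-lavandulol
Conditions: LiBH4, MeOH, Et2O, 0 °C
Reagents that add atoms: none
Why: Reductive cleavage of the N-acyl oxazolidinone to the primary alcohol with recovery of the auxiliary; the non-epimerizable conditions keep the stereocentre.

Step 7
Reactants: 15 (S)-lavandulol
Product: 16 (S)-lavandulyl triflate
Conditions: (CF3SO2)2O, 2,6-lutidine, CH2Cl2, −78 °C
Reagents that add atoms: trifluoromethanesulfonic anhydride, O=S(=O)(OS(=O)(=O)C(F)(F)F)C(F)(F)F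
Why: O-sulfonylation of the primary alcohol gives an electrophile reactive enough for a β-branched carbon; the stereocentre is not involved and the triflate is used at once.

Step 8
Reactants: 7 [3,5-digeranyl-2,4,6-trihydroxyphenyl][3,4-bis(triisopropylsilyloxy)phenyl]methanone; 16 (S)-lavandulyl triflate
Product: 18 (6R)-2-[3,4-bis(triisopropylsilyloxy)benzoyl]-4,6-digeranyl-3,5-dihydroxy-6-[(2R)-5-methyl-2-(prop-1-en-2-yl)hex-4-en-1-yl]cyclohexa-2,4-dien-1-one, via trilithium salt 17 (not isolated)
Conditions: LiN(SiMe3)2 (3.1 equiv), THF, −78 to 0 °C; then 16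
Reagents that add atoms: none
Why: Alkylative dearomatization: the lithium phenoxide aggregate is C-alkylated by SN2 at a geranyl-bearing ring carbon (the two are homotopic), so the side-chain centre is untouched and the new quaternary carbon forms as both epimers in about equal amounts, the (6R) epimer 18 being carried on and freed from the other in step 9.

Step 9
Reactants: 18 (6R)-2-[3,4-bis(triisopropylsilyloxy)benzoyl]-4,6-digeranyl-3,5-dihydroxy-6-[(2R)-5-methyl-2-(prop-1-en-2-yl)hex-4-en-1-yl]cyclohexa-2,4-dien-1-one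
Product: 19 (3R,4aR)-8-[3,4-bis(triisopropylsilyloxy)benzoyl]-4a,6-digeranyl-5-hydroxy-2,2-dimethyl-3-(3-methylbut-2-en-1-yl)-2,3,4,4a-tetrahydro-7H-chromen-7-one
Conditions: Co(salen) (C16H14CoN2O2, 5 mol%), 1-fluoro-2,4,6-trimethylpyridinium triflate, PhSiH3, PhCF3, 23 °C
Reagents that add atoms: none
Why: Proposed new method: a cobalt hydride formed from the Co(salen) catalyst, the silane and the N-fluoropyridinium oxidant should transfer a hydrogen atom only to the 1,1-disubstituted isopropenyl alkene (the five trisubstituted prenyl and geranyl alkenes react far more slowly), the tertiary C8 radical is oxidized through an alkylcobalt species of tetravalent cobalt to the cation level and is captured by the adjacent enol oxygen in a six-membered chair with the prenyl group equatorial, which for the (6R) epimer 18 is the oxygen on C1 (next to the aroyl-bearing carbon) whereas the (6S) epimer closes through the C5 oxygen and is removed here by chromatography as a constitutional isomer, so this C–O bond formation stores the C8 cation as an ionizable tertiary enol ether and frees 19 from the unwanted series without touching an existing stereocentre; the closest known reaction type is the Co(salen)/N-fluoropyridinium/silane radical-polar crossover hydroalkoxylation and lactonization of unactivated alkenes (Mukaiyama-type hydrogen-atom-transfer hydrofunctionalization), which has not been shown with a vinylogous acid as oxygen nucleophile or in a polyene of this kind.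

Step 10
Reactants: 19 (3R,4aR)-8-[3,4-bis(triisopropylsilyloxy)benzoyl]-4a,6-digeranyl-5-hydroxy-2,2-dimethyl-3-(3-methylbut-2-en-1-yl)-2,3,4,4a-tetrahydro-7H-chromen-7-one
Product: 20 (1S,5S,7R)-3-[3,4-bis(triisopropylsilyloxy)benzoyl]-1,5-digeranyl-4-hydroxy-8,8-dimethyl-7-(3-methylbut-2-en-1-yl)bicyclo[3.3.1]non-3-ene-2,9-dione
Conditions: HCO2H, 23 °C
Reagents that add atoms: none
Why: Formic acid should ionize the tertiary alkyl–oxygen bond of the vinylogous ester (as in tert-butyl ester solvolysis) faster than it protonates the trisubstituted alkenes, and the tethered C8 cation is trapped irreversibly by the geranyl-bearing enol carbon through a chair-like transition state with the prenyl group equatorial (Brønsted-acid cationic cyclization, formally a 1,3 O-to-C shift), which forms the C1–C8 bond and fixes C1 as S because the three-carbon chain can bridge the ring on one face only.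

Step 11
Reactants: 20 (1S,5S,7R)-3-[3,4-bis(triisopropylsilyloxy)benzoyl]-1,5-digeranyl-4-hydroxy-8,8-dimethyl-7-(3-methylbut-2-en-1-yl)bicyclo[3.3.1]non-3-ene-2,9-dione
Product: 21 (1S,5S,7R)-3-(3,4-dihydroxybenzoyl)-1,5-digeranyl-4-hydroxy-8,8-dimethyl-7-(3-methylbut-2-en-1-yl)bicyclo[3.3.1]non-3-ene-2,9-dione (target, CNP0178719.1)
Conditions: Bu4NF, AcOH, THF, 0 °C
Reagents that add atoms: none
Why: Buffered fluoride desilylation of the two aryl silyl ethers; no acid is present, so the enol cannot add to the prenyl or geranyl alkenes, and no stereocentre is affected.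

**Compound list**

1 | 3,4-dihydroxybenzonitrile | N#Cc1ccc(O)c(O)c1 | starting material
2 | 3,4-bis(triisopropylsilyloxy)benzonitrile | N#Cc1ccc(O[Si](C(C)C)(C(C)C)C(C)C)c(O[Si](C(C)C)(C(C)C)C(C)C)c1 | intermediate
3 | phloroglucinol (benzene-1,3,5-triol) | Oc1cc(O)cc(O)c1 | starting material
4 | ketiminium chloride: [3,4-bis(triisopropylsilyloxy)phenyl](2,4,6-trihydroxyphenyl)methaniminium chloride | [Cl-].[NH2+]=C(c1ccc(O[Si](C(C)C)(C(C)C)C(C)C)c(O[Si](C(C)C)(C(C)C)C(C)C)c1)c1c(O)cc(O)cc1O | intermediate (not isolated)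
5 | (2,4,6-trihydroxyphenyl)[3,4-bis(triisopropylsilyloxy)phenyl]methanone | O=C(c1ccc(O[Si](C(C)C)(C(C)C)C(C)C)c(O[Si](C(C)C)(C(C)C)C(C)C)c1)c1c(O)cc(O)cc1O | intermediate
6 | geranyl bromide, (2E)-1-bromo-3,7-dimethylocta-2,6-diene | CC(C)=CCC/C(C)=C/CBr | starting material
7 | [3,5-digeranyl-2,4,6-trihydroxyphenyl][3,4-bis(triisopropylsilyloxy)phenyl]methanone | O=C(c1ccc(O[Si](C(C)C)(C(C)C)C(C)C)c(O[Si](C(C)C)(C(C)C)C(C)C)c1)c1c(O)c(C/C=C(\C)CCC=C(C)C)c(O)c(C/C=C(\C)CCC=C(C)C)c1O | intermediate
8 | (S)-4-benzyloxazolidin-2-one | O=C1OC[C@H](Cc2ccccc2)N1 | starting material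
9 | 3-methylbut-2-enoyl chloride | CC(C)=CC(Cl)=O | starting material
10 | lithium oxazolidinide: N-lithio salt of (S)-4-benzyloxazolidin-2-one | [Li+].O=C1OC[C@H](Cc2ccccc2)[N-]1 | intermediate (not isolated)
11 | (S)-4-benzyl-3-(3-methylbut-2-enoyl)oxazolidin-2-one | CC(C)=CC(=O)N1[C@@H](Cc2ccccc2)COC1=O | intermediate
12 | prenyl bromide, 1-bromo-3-methylbut-2-ene | CC(C)=CCBr | starting material
13 | sodium dienolate: sodium (Z)-dienolate of 11 formed by γ-deprotonation | [Na+].[O-]/C(=C\C(C)=C)N1[C@@H](Cc2ccccc2)COC1=O | intermediate (not isolated)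
14 | (S)-4-benzyl-3-[(2S)-5-methyl-2-(prop-1-en-2-yl)hex-4-enoyl]oxazolidin-2-one | O=C(N1[C@@H](Cc2ccccc2)COC1=O)[C@@H](CC=C(C)C)C(C)=C | intermediate
15 | (S)-lavandulol, (2S)-5-methyl-2-(prop-1-en-2-yl)hex-4-en-1-ol | OC[C@@H](CC=C(C)C)C(C)=C | intermediate
16 | (S)-lavandulyl triflate, (2S)-5-methyl-2-(prop-1-en-2-yl)hex-4-en-1-yl trifluoromethanesulfonate | O=S(=O)(OC[C@@H](CC=C(C)C)C(C)=C)C(F)(F)F | intermediate
17 | trilithium salt: trilithium triphenoxide of 7 | [Li+].[Li+].[Li+].[O-]c1c(C/C=C(\C)CCC=C(C)C)c([O-])c(C(=O)c2ccc(O[Si](C(C)C)(C(C)C)C(C)C)c(O[Si](C(C)C)(C(C)C)C(C)C)c2)c([O-])c1C/C=C(\C)CCC=C(C)C | intermediate (not isolated)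
18 | (6R)-2-[3,4-bis(triisopropylsilyloxy)benzoyl]-4,6-digeranyl-3,5-dihydroxy-6-[(2R)-5-methyl-2-(prop-1-en-2-yl)hex-4-en-1-yl]cyclohexa-2,4-dien-1-one | CC(C)=CCC/C(C)=C/C[C@]1(C[C@@H](CC=C(C)C)C(C)=C)C(=O)C(C(=O)c2ccc(O[Si](C(C)C)(C(C)C)C(C)C)c(O[Si](C(C)C)(C(C)C)C(C)C)c2)=C(O)C(C/C=C(\C)CCC=C(C)C)=C1O | intermediate
19 | (3R,4aR)-8-[3,4-bis(triisopropylsilyloxy)benzoyl]-4a,6-digeranyl-5-hydroxy-2,2-dimethyl-3-(3-methylbut-2-en-1-yl)-2,3,4,4a-tetrahydro-7H-chromen-7-one | CC(C)=CCC/C(C)=C/C[C@]12C[C@@H](CC=C(C)C)C(C)(C)OC1=C(C(=O)c3ccc(O[Si](C(C)C)(C(C)C)C(C)C)c(O[Si](C(C)C)(C(C)C)C(C)C)c3)C(=O)C(C/C=C(\C)CCC=C(C)C)=C2O | intermediate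
20 | (1S,5S,7R)-3-[3,4-bis(triisopropylsilyloxy)benzoyl]-1,5-digeranyl-4-hydroxy-8,8-dimethyl-7-(3-methylbut-2-en-1-yl)bicyclo[3.3.1]non-3-ene-2,9-dione | CC(C)=CCC/C(C)=C/C[C@]12C[C@@H](CC=C(C)C)C(C)(C)[C@](C/C=C(\C)CCC=C(C)C)(C(=O)C(C(=O)c3ccc(O[Si](C(C)C)(C(C)C)C(C)C)c(O[Si](C(C)C)(C(C)C)C(C)C)c3)=C1O)C2=O | intermediate
21 | (1S,5S,7R)-3-(3,4-dihydroxybenzoyl)-1,5-bis[(2E)-3,7-dimethylocta-2,6-dien-1-yl]-4-hydroxy-8,8-dimethyl-7-(3-methylbut-2-en-1-yl)bicyclo[3.3.1]non-3-ene-2,9-dione | CC(C)=CCC/C(C)=C/C[C@]12C[C@@H](CC=C(C)C)C(C)(C)[C@](C/C=C(\C)CCC=C(C)C)(C(=O)C(C(=O)c3ccc(O)c(O)c3)=C1O)C2=O | target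

**Step count and risks**

Total step count: 11. Longest linear sequence: 8 (steps 4 to 11, from 8 and 9).

The three steps most likely to fail:

Step 9 (the new C–O bond formation). The cobalt hydride may not discriminate well enough between the isopropenyl group and the five trisubstituted alkenes, the N-fluoropyridinium salt may fluorinate the enol, or the C8 cation may be taken by carbon or by a neighbouring alkene instead of oxygen. The fallback uses known chemistry and leaves the ether out: the mixture of 18 and its (6S) epimer is stirred in formic acid, the established Brønsted-acid cationic cyclization of lavandulyl-substituted dearomatized acylphloroglucinols by alkene protonation, and 20 is separated by chromatography from the 7-epimeric bicycle of the other series. This fallback sets out from 18 and comes back at 20; it makes no new compound (F0).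

Step 8 (alkylative dearomatization). The hard triflate may alkylate oxygen, the quaternization is hindered, and there is no facial control. The fallback changes the order so that the triflate meets an unhindered ring CH and the quaternary carbon is made by the soft allylic bromide. Ketone 5 is deprotonated with LiN(SiMe3)2 and C-alkylated by 16 at a free ring carbon to give the C-lavandulyl ketone F1. Geranyl bromide 6 and DBU then geranylate the remaining ring CH to the lavandulyl geranyl ketone F2, and a second equivalent quaternizes the lavandulyl-bearing carbon (lupulone-type C-allylation). The regioisomer and the epimer are removed as cyclic ethers after step 9. This fallback sets out from 5 and comes back at 18.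

Step 10 (formic acid O-to-C shift). Formic acid may add to or cyclize the geranyl groups, the cation may return to oxygen or eliminate, and a 1,2-hydride shift from C7 would erode that centre. The fallback moves to an aprotic Lewis-acid manifold: 19 is silylated with N,O-bis(trimethylsilyl)acetamide to the trimethylsilyl ether F3. Catalytic Me3SiOTf in CH2Cl2 at −78 °C then ionizes the tertiary ether and the silyl dienol ether carbon takes the cation (Reetz-type tert-alkylation, here intramolecular). This gives the silyl enol ether F4 of the bicycle, which is hydrolysed on work-up. This fallback sets out from 19 and comes back at 20.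

Further compounds

F1 | step 8 | C-lavandulyl ketone: [2,4,6-trihydroxy-3-[(2R)-5-methyl-2-(prop-1-en-2-yl)hex-4-en-1-yl]phenyl][3,4-bis(triisopropylsilyloxy)phenyl]methanone | O=C(c1ccc(O[Si](C(C)C)(C(C)C)C(C)C)c(O[Si](C(C)C)(C(C)C)C(C)C)c1)c1c(O)cc(O)c(C[C@@H](CC=C(C)C)C(C)=C)c1O
F2 | step 8 | lavandulyl geranyl ketone: [3-geranyl-2,4,6-trihydroxy-5-[(2R)-5-methyl-2-(prop-1-en-2-yl)hex-4-en-1-yl]phenyl][3,4-bis(triisopropylsilyloxy)phenyl]methanone | O=C(c1ccc(O[Si](C(C)C)(C(C)C)C(C)C)c(O[Si](C(C)C)(C(C)C)C(C)C)c1)c1c(O)c(C/C=C(\C)CCC=C(C)C)c(O)c(C[C@@H](CC=C(C)C)C(C)=C)c1O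
F0 | step 9 | none | none
F3 | step 10 | trimethylsilyl ether of 19 (silylated at the 5-hydroxy group) | CC(C)=CCC/C(C)=C/C[C@]12C[C@@H](CC=C(C)C)C(C)(C)OC1=C(C(=O)c3ccc(O[Si](C(C)C)(C(C)C)C(C)C)c(O[Si](C(C)C)(C(C)C)C(C)C)c3)C(=O)C(C/C=C(\C)CCC=C(C)C)=C2O[Si](C)(C)C
F4 | step 10 | silyl enol ether of 20 (trimethylsilyl on the enol oxygen next to C1) | CC(C)=CCC/C(C)=C/C[C@]12C[C@@H](CC=C(C)C)C(C)(C)[C@](C/C=C(\C)CCC=C(C)C)(C(O[Si](C)(C)C)=C(C(=O)c3ccc(O[Si](C(C)C)(C(C)C)C(C)C)c(O[Si](C(C)C)(C(C)C)C(C)C)c3)C1=O)C2=O
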